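**Plan**
- Retrosynthesis: the C6–O ester bond is cut first (isoferulic acid), then the C6–C7 bond of ring B, then C4–CH3, C5–C6 and C10–C9 of a ring A cyclohexanone.
- Enabling feature: ring B (C5–C10) carries the C6 oxygen next to the isopropyl-bearing C7. A C6 aldehyde on C5 and a homoprenyl arm (C9–C8–C7=C11) on C10 form this 1,2-pattern in a type 1 carbonyl-ene closure.
- Forward: ring A is the starting enone; the arm is added to C10, C6 to C5 and the methyl to C4; ring B closes in the ene step; the ester is attached last.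
- Stereochemistry: C10 from a copper/chiral carbene conjugate addition; C5 anti to the arm in the enol silane alkylation; C4 by equatorial Grignard attack; C7 and C6 from the chair ene transition state; C6 then inverted through the ketone by hydride from the α face.

Key step: step 6

Remark: eudesmane numbering (C4 carbinol, C5 ring-fusion CH, C6 ester carbon, C7 isopropyl-bearing carbon, C10 quaternary carbon) and α/β (C10 methyl = β) are used for all intermediates, also before ring B exists.

**Route**

Step 1
Reactants: 1 3-methylcyclohex-2-en-1-one; 2 5-bromo-2-methylpent-2-ene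
Product: 5 trimethyl{[(3R)-3-methyl-3-(4-methylpent-3-en-1-yl)cyclohex-1-en-1-yl]oxy}silane, via (4-methylpent-3-en-1-yl)magnesium bromide 3 (not isolated), via bromomagnesium enolate 4 (not isolated)
Conditions: Mg, Et2O, 35 °C; then 1, Cu(OTf)2 (3 mol %), chiral imidazolinium chloride (carbene ligand precursor, 4 mol %, enantiomer giving R at C10), Et2O, −30 °C; then Me3SiCl, Et3N, HMPA, −30 °C → rt
Reagents that add atoms: chlorotrimethylsilane, C[Si](C)(C)Cl
Why: Copper-catalysed asymmetric conjugate addition of the Grignard reagent to the β-methyl enone builds the quaternary C10 with the chiral carbene ligand choosing the enone face, and O-silylation of the magnesium enolate fixes the enolate position at C4/C5.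

Step 2
Reactants: 5 trimethyl{[(3R)-3-methyl-3-(4-methylpent-3-en-1-yl)cyclohex-1-en-1-yl]oxy}silane; 6 trimethyl orthoformate
Product: 7 (2S,3R)-2-(dimethoxymethyl)-3-methyl-3-(4-methylpent-3-en-1-yl)cyclohexan-1-one (dimethoxymethyl group trans to the homoprenyl arm)
Conditions: Me3SiOTf (10 mol %), CH2Cl2, −78 °C
Reagents that add atoms: none
Why: Mukaiyama-type alkylation of the enol silane by the dimethoxycarbenium ion forms C5–C6 only at the carbon fixed in step 1; C5 is set kinetically by attack anti to the homoprenyl arm, a bias expected to be modest because methyl and homoprenyl differ little in size.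

Step 3
Reactants: 7 (2S,3R)-2-(dimethoxymethyl)-3-methyl-3-(4-methylpent-3-en-1-yl)cyclohexan-1-one
Product: 8 (1S,2R,3R)-2-(dimethoxymethyl)-1,3-dimethyl-3-(4-methylpent-3-en-1-yl)cyclohexan-1-ol (4β-OH, cis to the acetal and to the C10 methyl)
Conditions: MeMgBr, anhydrous CeCl3, THF, −78 → 0 °C
Reagents that add atoms: methylmagnesium bromide, C[Mg]Br
Why: Grignard 1,2-addition with CeCl3 (suppresses enolisation) occurs by equatorial attack, anti to the axial C10 methyl in the chair that keeps the chelating dimethoxymethyl group equatorial, giving the axial 4β alcohol.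

Step 4
Reactants: 8 (1S,2R,3R)-2-(dimethoxymethyl)-1,3-dimethyl-3-(4-methylpent-3-en-1-yl)cyclohexan-1-ol
Product: 9 triethyl{[(1S,2R,3R)-2-(dimethoxymethyl)-1,3-dimethyl-3-(4-methylpent-3-en-1-yl)cyclohexyl]oxy}silane
Conditions: KN(SiMe3)2, THF, −78 °C; then Et3SiCl, −78 → 0 °C
Reagents that add atoms: chlorotriethylsilane, CC[Si](Cl)(CC)CC
Why: O-silylation of the potassium alkoxide protects the hindered tertiary alcohol without a Lewis acid that could ionise the acetal onto the alkene (Prins closure).

Step 5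
Reactants: 9 triethyl{[(1S,2R,3R)-2-(dimethoxymethyl)-1,3-dimethyl-3-(4-methylpent-3-en-1-yl)cyclohexyl]oxy}silane
Product: 10 (1R,2R,6S)-2,6-dimethyl-2-(4-methylpent-3-en-1-yl)-6-[(triethylsilyl)oxy]cyclohexane-1-carbaldehyde (C1 = C5, C2 = C10, C6 = C4 of the eudesmane; aldehyde and homoprenyl arm trans-diequatorial)
Conditions: PPTS (cat.), acetone–H2O (9:1), 40 °C
Reagents that add atoms: water, O
Why: Mild acid-catalysed acetal hydrolysis frees the aldehyde, since water intercepts the oxocarbenium ion faster than the alkene can, while the tertiary silyl ether and the C5 configuration should survive.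

Step 6
Reactants: 10 (1R,2R,6S)-2,6-dimethyl-2-(4-methylpent-3-en-1-yl)-6-[(triethylsilyl)oxy]cyclohexane-1-carbaldehyde
Product: 11 (4S,5S,6S,7S,10R)-4-[(triethylsilyl)oxy]eudesm-11-en-6-ol (4β-silyloxy; 5α-H; 6α-OH; 7β-isopropenyl)
Conditions: Me2AlCl (1.5 equiv), CH2Cl2, −78 → −40 °C
Reagents that add atoms: none
Why: Me2AlCl coordinates the C6 aldehyde; C7 of the trisubstituted alkene then bonds to the carbonyl carbon while a hydrogen of a C11 methyl group moves to oxygen, in one step or through a short-lived tertiary C11 cation. This is the Lewis-acid type 1 intramolecular carbonyl-ene reaction known from citronellal-type 6-alkenals, which give isopulegol-type 2-(prop-1-en-2-yl)cyclohexanols. Ring B closes in the 6-exo mode with respect to the alkene (C7 inside the ring; C11 outside) through a chair fused to the ring A chair. C7 is controlled by C5 and C10: their equatorial aldehyde and homoprenyl arm allow only a trans-decalin chair, in which the developing propenyl group sits equatorial (7β). C6 is controlled by the same chair, the aluminium-bound oxygen lying equatorial (6α) and anti to the C7 substituent because an axial oxygen would clash with the axial C10 methyl and the C4 silyloxy group. The step needs ene closure to outrun β-elimination of the C4 silyloxy group and chloride capture of the cation; the silyl ether (a poor leaving group and poor chelator), the low temperature and the proton-scavenging methylaluminium reagent should secure this.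

Step 7
Reactants: 11 (4S,5S,6S,7S,10R)-4-[(triethylsilyl)oxy]eudesm-11-en-6-ol
Product: 12 (4S,5S,6S,7S,10R)-4-[(triethylsilyl)oxy]eudesman-6-ol (6α-OH; 7β-isopropyl)
Conditions: H2 (1 atm), Pd/C (10 %), EtOAc, rt
Reagents that add atoms: none
Why: Heterogeneous catalytic hydrogenation saturates the unhindered 1,1-disubstituted alkene to the isopropyl group; no stereocentre is formed and the silyl ether is inert in ethyl acetate.

Step 8
Reactants: 12 (4S,5S,6S,7S,10R)-4-[(triethylsilyl)oxy]eudesman-6-ol
Product: 13 (4S,5R,7S,10R)-4-[(triethylsilyl)oxy]eudesman-6-one (5α-H; 7β-isopropyl)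
Conditions: Dess–Martin periodinane, CH2Cl2, 0 °C → rt
Reagents that add atoms: none
Why: Dess–Martin oxidation converts the hindered secondary alcohol into the ketone under near-neutral conditions that should leave the β-silyloxy group and the epimerisable C5 and C7 untouched.

Step 9
Reactants: 13 (4S,5R,7S,10R)-4-[(triethylsilyl)oxy]eudesman-6-one
Product: 14 (4S,5S,6R,7S,10R)-4-[(triethylsilyl)oxy]eudesman-6-ol (6β-OH, axial)
Conditions: LiBH(s-Bu)3, THF, −78 → 0 °C
Reagents that add atoms: none
Why: Hydride reduction by the bulky trialkylborohydride from the α face (equatorial approach), the β face being blocked by the axial C10 methyl and the axial C4 silyloxy group, gives the axial 6β alcohol.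

Step 10
Reactants: 14 (4S,5S,6R,7S,10R)-4-[(triethylsilyl)oxy]eudesman-6-ol
Product: 15 (4S,5S,6R,7S,10R)-eudesmane-4,6-diol (4β,6β-diol; 5α-H)
Conditions: HF·pyridine, THF, 0 °C → rt
Reagents that add atoms: none
Why: Fluoride-driven desilylation frees the tertiary alcohol, leaving the secondary 6β hydroxyl as the only readily acylated position.

Step 11
Reactants: 16 isoferulic acid [(2E)-3-(3-hydroxy-4-methoxyphenyl)prop-2-enoic acid]
Product: 18 (2E)-3-{3-[(tert-butyldimethylsilyl)oxy]-4-methoxyphenyl}prop-2-enoic acid, via bis-silylated silyl ester 17 (not isolated)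
Conditions: TBSCl, imidazole, DMF, rt; then AcOH–THF–H2O, rt
Reagents that add atoms: tert-butylchlorodimethylsilane, CC(C)(C)[Si](C)(C)Cl
Why: Silylation of both acidic hydroxyls followed by selective hydrolysis of the labile silyl ester masks only the phenol, so the activated acid cannot acylate itself.

Step 12
Reactants: 15 (4S,5S,6R,7S,10R)-eudesmane-4,6-diol; 18 (2E)-3-{3-[(tert-butyldimethylsilyl)oxy]-4-methoxyphenyl}prop-2-enoic acid
Product: 20 (4S,5S,6R,7S,10R)-4-hydroxyeudesman-6-yl (2E)-3-{3-[(tert-butyldimethylsilyl)oxy]-4-methoxyphenyl}prop-2-enoate, via mixed anhydride 19 (not isolated)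
Conditions: 2,4,6-trichlorobenzoyl chloride, Et3N, THF, rt; then 15, DMAP, toluene, 80 °C
Reagents that add atoms: none
Why: Yamaguchi esterification, in which DMAP turns the mixed anhydride into an acylpyridinium ion that acylates the secondary 6β hydroxyl with retention at C6, the tertiary C4 hydroxyl being too hindered to compete.

Step 13
Reactants: 20 (4S,5S,6R,7S,10R)-4-hydroxyeudesman-6-yl (2E)-3-{3-[(tert-butyldimethylsilyl)oxy]-4-methoxyphenyl}prop-2-enoate
Product: 21 (4S,5S,6R,7S,10R)-4-hydroxyeudesman-6-yl (2E)-3-(3-hydroxy-4-methoxyphenyl)prop-2-enoate (CNP0291757.1)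
Conditions: Bu4NF, AcOH, THF, 0 °C
Reagents that add atoms: none
Why: Buffered fluoride cleaves the aryl silyl ether, which is far more labile than the hindered ester, so the target should form without ester cleavage or acyl migration.

**Compound list**

1 | 3-methylcyclohex-2-en-1-one | CC1=CC(=O)CCC1 | starting material
2 | 5-bromo-2-methylpent-2-ene | CC(C)=CCCBr | starting material
3 | (4-methylpent-3-en-1-yl)magnesium bromide | CC(C)=CCC[Mg]Br | intermediate
4 | bromo{[(3R)-3-methyl-3-(4-methylpent-3-en-1-yl)cyclohex-1-en-1-yl]oxy}magnesium | Br[Mg]OC1=C[C@](C)(CCC1)CCC=C(C)C | intermediate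
5 | trimethyl{[(3R)-3-methyl-3-(4-methylpent-3-en-1-yl)cyclohex-1-en-1-yl]oxy}silane | C[Si](C)(C)OC1=C[C@](C)(CCC1)CCC=C(C)C | intermediate
6 | trimethyl orthoformate | COC(OC)OC | starting material
7 | (2S,3R)-2-(dimethoxymethyl)-3-methyl-3-(4-methylpent-3-en-1-yl)cyclohexan-1-one | COC(OC)[C@@H]1[C@](C)(CCCC1=O)CCC=C(C)C | intermediate
8 | (1S,2R,3R)-2-(dimethoxymethyl)-1,3-dimethyl-3-(4-methylpent-3-en-1-yl)cyclohexan-1-ol | COC(OC)[C@@H]1[C@](C)(CCC[C@]1(C)O)CCC=C(C)C | intermediate
9 | triethyl{[(1S,2R,3R)-2-(dimethoxymethyl)-1,3-dimethyl-3-(4-methylpent-3-en-1-yl)cyclohexyl]oxy}silane | COC(OC)[C@@H]1[C@](C)(CCC[C@]1(C)O[Si](CC)(CC)CC)CCC=C(C)C | intermediate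
10 | (1R,2R,6S)-2,6-dimethyl-2-(4-methylpent-3-en-1-yl)-6-[(triethylsilyl)oxy]cyclohexane-1-carbaldehyde | O=C[C@@H]1[C@](C)(CCC[C@]1(C)O[Si](CC)(CC)CC)CCC=C(C)C | intermediate
11 | (4S,5S,6S,7S,10R)-4-[(triethylsilyl)oxy]eudesm-11-en-6-ol | O[C@@H]1[C@@H]2[C@](C)(CCC[C@]2(C)O[Si](CC)(CC)CC)CC[C@H]1C(C)=C | intermediate
12 | (4S,5S,6S,7S,10R)-4-[(triethylsilyl)oxy]eudesman-6-ol | O[C@@H]1[C@@H]2[C@](C)(CCC[C@]2(C)O[Si](CC)(CC)CC)CC[C@H]1C(C)C | intermediate
13 | (4S,5R,7S,10R)-4-[(triethylsilyl)oxy]eudesman-6-one | O=C1[C@@H]2[C@](C)(CCC[C@]2(C)O[Si](CC)(CC)CC)CC[C@H]1C(C)C | intermediate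
14 | (4S,5S,6R,7S,10R)-4-[(triethylsilyl)oxy]eudesman-6-ol | O[C@H]1[C@@H]2[C@](C)(CCC[C@]2(C)O[Si](CC)(CC)CC)CC[C@H]1C(C)C | intermediate
15 | (4S,5S,6R,7S,10R)-eudesmane-4,6-diol | O[C@H]1[C@@H]2[C@](C)(CCC[C@]2(C)O)CC[C@H]1C(C)C | intermediate
16 | isoferulic acid | COc1ccc(/C=C/C(=O)O)cc1O | starting material
17 | tert-butyldimethylsilyl (2E)-3-{3-[(tert-butyldimethylsilyl)oxy]-4-methoxyphenyl}prop-2-enoate | COc1ccc(/C=C/C(=O)O[Si](C)(C)C(C)(C)C)cc1O[Si](C)(C)C(C)(C)C | intermediate
18 | (2E)-3-{3-[(tert-butyldimethylsilyl)oxy]-4-methoxyphenyl}prop-2-enoic acid | COc1ccc(/C=C/C(=O)O)cc1O[Si](C)(C)C(C)(C)C | intermediate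
19 | (2E)-3-{3-[(tert-butyldimethylsilyl)oxy]-4-methoxyphenyl}prop-2-enoic 2,4,6-trichlorobenzoic anhydride | COc1ccc(/C=C/C(=O)OC(=O)c2c(Cl)cc(Cl)cc2Cl)cc1O[Si](C)(C)C(C)(C)C | intermediate
20 | (4S,5S,6R,7S,10R)-4-hydroxyeudesman-6-yl (2E)-3-{3-[(tert-butyldimethylsilyl)oxy]-4-methoxyphenyl}prop-2-enoate | COc1ccc(/C=C/C(=O)O[C@H]2[C@@H]3[C@](C)(CCC[C@]3(C)O)CC[C@H]2C(C)C)cc1O[Si](C)(C)C(C)(C)C | intermediate
21 | (4S,5S,6R,7S,10R)-4-hydroxyeudesman-6-yl (2E)-3-(3-hydroxy-4-methoxyphenyl)prop-2-enoate | COc1ccc(/C=C/C(=O)O[C@H]2[C@@H]3[C@](C)(CCC[C@]3(C)O)CC[C@H]2C(C)C)cc1O | target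

**Step count**
Total: 13 steps. Longest linear sequence: 12 steps (steps 1–10, 12, 13); step 11 is the side branch.

**Steps most likely to fail**

1. Step 2 — poor facial selectivity in the C–C bond formation at C5. The two enolate faces differ only by a methyl and a primary alkyl chain on C10, so attack from both sides is likely. The wrong C5 epimer would carry its own C4 configuration through step 3 and could only close to a cis-fused decalin in step 6. It would be separated there, which costs material but not purity; the unwanted epimer of 7 could also be re-equilibrated with DBU and recycled.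
 Fallback (from 5, returning at 10): C6 is introduced at the alcohol level under catalyst control instead of substrate control. Hydroxymethylation of 5 with aqueous formaldehyde, Sc(OTf)3 and a chiral 2,2'-bipyridine diol ligand (DME–H2O, −20 °C) should give the hydroxymethyl ketone F1, the ligand and not the C10 substituents choosing the C5 face. Et3SiCl and imidazole would give the primary silyl ether F2. MeMgBr with CeCl3 would add as in step 3 to the tertiary alcohol F3. KN(SiMe3)2 and Et3SiCl would give the bis(silyl) ether F4. Swern oxidation [(COCl)2, DMSO, Et3N] converts a primary triethylsilyl ether directly into the aldehyde and leaves the tertiary one, giving 10.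

2. Step 6 — β-elimination (or Lewis-acid ionisation) of the C4 silyloxy group competing with ring closure, and methyl transfer from aluminium to the hindered aldehyde.
 Fallback (from 8, returning at 15): the elimination is accepted and C4/C5 are set after ring B exists; any C4/C5 stereoisomer of 8 serves, so this also removes the selectivity problem of step 2. 2 M HCl in THF at rt should hydrolyse the acetal and dehydrate the aldol to the conjugated enal F5, which has no β-leaving group. Me2AlCl (CH2Cl2, −78 → 0 °C) should close ring B by the same type 1 carbonyl-ene reaction to eudesma-4,11-dien-6β-ol F6. The 7β-isopropenyl group follows from the chair with the axial C10 methyl, and the oxygen should lie axial to avoid A(1,3) strain with the C4 methyl; a 6α epimer would be converged by MnO2 oxidation and hydride reduction from the α face. VO(acac)2 with t-BuOOH would epoxidise the tetrasubstituted alkene syn to the allylic hydroxyl, giving the 4β,5β-epoxy alcohol F7. Dess–Martin oxidation would give the epoxy ketone F8. SmI2 (THF–MeOH, −78 °C) would cleave the C5–O bond, and protonation of the samarium enolate from the α face should give the trans-fused 4β-hydroxy-5α-eudesm-11-en-6-one F9. H2 with Pd/C would give 4β-hydroxy-5α-eudesman-6-one F10, and LiBH(s-Bu)3 would reduce it from the α face to 15.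

3. Step 12 — incomplete acylation of the axial 6β hydroxyl, which is flanked by the axial C10 methyl and C4 hydroxyl and by the C7 isopropyl group.
 Fallback (from 15, returning at 20): the cinnamate is built on a small ester already in place. Bromoacetyl bromide and pyridine (CH2Cl2, 0 °C) would acylate the 6β hydroxyl with a small, very reactive acyl donor to the bromoacetate F11. P(OEt)3 at 110 °C (Arbuzov reaction) would give the phosphonoacetate F12. A Horner–Wadsworth–Emmons reaction (LiCl, DBU, MeCN) with the silylated isovanillin F13 (from isovanillin, TBSCl, imidazole) would form the (E)-alkene and give 20.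

**Further compounds**

F1 | step 2 | (2S,3R)-2-(hydroxymethyl)-3-methyl-3-(4-methylpent-3-en-1-yl)cyclohexan-1-one | OC[C@@H]1[C@](C)(CCCC1=O)CCC=C(C)C
F2 | step 2 | (2S,3R)-3-methyl-3-(4-methylpent-3-en-1-yl)-2-{[(triethylsilyl)oxy]methyl}cyclohexan-1-one | CC[Si](CC)(CC)OC[C@@H]1[C@](C)(CCCC1=O)CCC=C(C)C
F3 | step 2 | (1S,2S,3R)-1,3-dimethyl-3-(4-methylpent-3-en-1-yl)-2-{[(triethylsilyl)oxy]methyl}cyclohexan-1-ol | CC[Si](CC)(CC)OC[C@@H]1[C@](C)(CCC[C@]1(C)O)CCC=C(C)C
F4 | step 2 | triethyl{[(1S,2S,3R)-1,3-dimethyl-3-(4-methylpent-3-en-1-yl)-2-{[(triethylsilyl)oxy]methyl}cyclohexyl]oxy}silane | CC[Si](CC)(CC)OC[C@@H]1[C@](C)(CCC[C@]1(C)O[Si](CC)(CC)CC)CCC=C(C)C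
F5 | step 6 | (6R)-2,6-dimethyl-6-(4-methylpent-3-en-1-yl)cyclohex-1-ene-1-carbaldehyde | O=CC1=C(C)CCC[C@]1(C)CCC=C(C)C
F6 | step 6 | (6R,7S,10R)-eudesma-4,11-dien-6-ol (6β-OH; 7β-isopropenyl) | O[C@H]1C2=C(C)CCC[C@]2(C)CC[C@H]1C(C)=C
F7 | step 6 | 4β,5β-epoxyeudesm-11-en-6β-ol | O[C@H]1[C@]23O[C@@]2(C)CCC[C@]3(C)CC[C@H]1C(C)=C
F8 | step 6 | 4β,5β-epoxyeudesm-11-en-6-one | O=C1[C@]23O[C@@]2(C)CCC[C@]3(C)CC[C@H]1C(C)=C
F9 | step 6 | 4β-hydroxy-5α-eudesm-11-en-6-one | O=C1[C@@H]2[C@](C)(CCC[C@]2(C)O)CC[C@H]1C(C)=C
F10 | step 6 | 4β-hydroxy-5α-eudesman-6-one | O=C1[C@@H]2[C@](C)(CCC[C@]2(C)O)CC[C@H]1C(C)C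
F11 | step 12 | (4S,5S,6R,7S,10R)-4-hydroxyeudesman-6-yl bromoacetate | BrCC(=O)O[C@H]1[C@@H]2[C@](C)(CCC[C@]2(C)O)CC[C@H]1C(C)C
F12 | step 12 | (4S,5S,6R,7S,10R)-4-hydroxyeudesman-6-yl (diethoxyphosphoryl)acetate | CCOP(=O)(OCC)CC(=O)O[C@H]1[C@@H]2[C@](C)(CCC[C@]2(C)O)CC[C@H]1C(C)C
F13 | step 12 | 3-[(tert-butyldimethylsilyl)oxy]-4-methoxybenzaldehyde | COc1ccc(C=O)cc1O[Si](C)(C)C(C)(C)C
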